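**Retrosynthetic overview**
- The target is the (2R,3R)-taxifolin core carrying a trans-dihydrobenzofuran across C-2'/O-3' of the B ring. The furan ring is closed last by acid-mediated O3'→C7 benzylic etherification, after C9 is unveiled by ozonolysis of a dihydropyran.
- Key disconnection: the C2'–C8 bond, made by an aromatic Claisen ([3,3]) rearrangement of a taxifolin 3'-O-(6-aryl-dihydropyran-3-yl) ether. The ether oxygen forces attack at C-2'.
- The ether comes from Pd(0) allylic etherification of 7,4'-bis-MOM taxifolin with a C-aryl pseudoglycal acetate, itself made by Pd(II) C-arylation of 3,4-di-O-acetyl-L-arabinal with a guaiacyl boronic acid.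
- Stereochemistry: C2/C3 are bought in (+)-taxifolin; C8 comes by suprafacial 1,3-transfer from arabinose C4; C7 is set trans to C8 in the ring closure.
- Ring order: chromanone (bought) → sacrificial dihydropyran (arabinose C1–C3 become C7–C9; C4, C5 and the ring O leave as ethylene glycol) → dihydrobenzofuran.

Assumption: no regioselective 4'-O-protection of taxifolin is assumed; the 7,4'- and 7,3'-bis-MOM isomers from step 1 are taken to be separable by chromatography. Nothing in this route has been run; conditions are proposals.

**Step 1**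
Reactants: 1, (+)-taxifolin [(2R,3R)-dihydroquercetin]
Product: 2, (2R,3R)-3,5-dihydroxy-2-[3-hydroxy-4-(methoxymethoxy)phenyl]-7-(methoxymethoxy)chroman-4-one
Conditions: MOMCl (2.1 equiv), i-Pr2NEt, THF/CH2Cl2, 0 °C → rt; separate from the 7,3'-isomer (recycle to 1 with HCl/MeOH)
Reagents that add atoms: chloromethyl methyl ether, COCCl
Why: Williamson-type O-alkylation takes the most acidic 7-OH first and then one catechol OH with little 3'/4' bias (expect roughly 1:1, so 2 is isolated), while the chelated 5-OH and the 3-OH stay free and no stereocentre is touched.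

**Step 2**
Reactants: 3, 3,4-di-O-acetyl-L-arabinal; 4, [4-(benzyloxy)-3-methoxyphenyl]boronic acid
Product: 5, (3R,6S)-6-[4-(benzyloxy)-3-methoxyphenyl]-3,6-dihydro-2H-pyran-3-yl acetate (aryl and OAc trans)
Conditions: Pd(OAc)2 (10 mol %), 4 (1.8 equiv), MeCN, rt
Reagents that add atoms: the aryl group of 4, COc1cc(B(O)O)ccc1OCc1ccccc1
Why: Pd(II) carbon-Ferrier-type C-glycosylation (transmetalation, syn-carbopalladation of the enol ether anti to the C3 acetate, anti-β-acetoxy elimination) sets the new aryl-bearing centre from the glycal C3 acetate and leaves the arabinose C4 acetate trans to the aryl group.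

**Step 3**
Reactants: 2 and 5
Product: 6, (2R,3R)-2-[3-{[(3R,6S)-6-(4-benzyloxy-3-methoxyphenyl)-3,6-dihydro-2H-pyran-3-yl]oxy}-4-(methoxymethoxy)phenyl]-3,5-dihydroxy-7-(methoxymethoxy)chroman-4-one
Conditions: Pd(PPh3)4 (5 mol %), i-Pr2NEt (1.5 equiv), THF, 45–50 °C
Reagents that add atoms: none (Pd, phosphine and base are not incorporated)
Why: Tsuji–Trost allylic etherification by the only unchelated free phenol (3'-OH) proceeds with double inversion (net retention) at the terminus remote from the aryl-bearing carbon, so the aryloxy group stays trans to the guaiacyl group.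

**Step 4 (key step)**
Reactants: 6
Product: 7, (2R,3R)-2-{2-[(2S,3R)-2-(4-benzyloxy-3-methoxyphenyl)-3,6-dihydro-2H-pyran-3-yl]-3-hydroxy-4-(methoxymethoxy)phenyl}-3,5-dihydroxy-7-(methoxymethoxy)chroman-4-one
Conditions: degassed 1,2-dichlorobenzene (0.05 M), BHT (cat.), 160 °C, sealed tube (or Eu(fod)3 10 mol %, PhCl, 110 °C)
Reagents that add atoms: none
Why: Aromatic Claisen ([3,3]-sigmatropic) rearrangement: C-2' is the only unsubstituted ortho carbon, and the ring-locked allyl unit forces suprafacial delivery of the arene to the face the oxygen leaves (anti to the guaiacyl group), so the arabinose-derived C–O centre is transferred 1,3 to C8 before tautomerisation to the phenol.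

**Step 5**
Reactants: 7
Product: 8, (2R,3R)-2-{2-[(1S,2S)-1-(4-benzyloxy-3-methoxyphenyl)-3-hydroxy-1-(2-hydroxyethoxy)propan-2-yl]-3-hydroxy-4-(methoxymethoxy)phenyl}-3,5-dihydroxy-7-(methoxymethoxy)chroman-4-one
Conditions: O3 (to Sudan III end-point), CH2Cl2/MeOH 4:1, −78 °C; PPh3, −78 → 0 °C; then NaBH4, −40 → −10 °C (one pot)
Reagents that add atoms: ozone, [O-][O+]=O (supplies the two new hydroxyl oxygens)
Why: Ozonolysis of the only alkene followed by low-temperature borohydride reduction (aldehyde/lactol far faster than the H-bonded vinylogous-ester C4 ketone) turns one alkene carbon into the C9 CH2OH and the other into a 2-hydroxyethyl ether on the benzylic oxygen; immediate reduction keeps the α-aryl aldehyde from epimerising C8.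

**Step 6**
Reactants: 8
Product: 9, (2R,3R)-2-[(2R,3S)-2-(4-benzyloxy-3-methoxyphenyl)-7-hydroxy-3-(hydroxymethyl)-2,3-dihydro-1-benzofuran-4-yl]-3,5,7-trihydroxychroman-4-one
Conditions: HCl (ca. 1.5 M) in MeOH/THF, 45 °C, dilute (0.01 M)
Reagents that add atoms: none
Why: Acidic methanolysis removes both MOM groups and ionises the 4-alkoxybenzylic ether (ethylene glycol leaves); 5-exo capture of the benzylic cation by the adjacent 3'-phenol (biomimetic phenylcoumaran closure) gives the thermodynamically preferred 2,3-trans ring, i.e. 2R set by C8, which is also the outcome of invertive displacement of the original C–O bond.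

**Step 7**
Reactants: 9
Product: 10, target: (2R,3R)-3,5,7-trihydroxy-2-[(2R,3S)-7-hydroxy-2-(4-hydroxy-3-methoxyphenyl)-3-(hydroxymethyl)-2,3-dihydro-1-benzofuran-4-yl]chroman-4-one
Conditions: H2 (1 atm), 10 % Pd/C, EtOAc/MeOH, rt, stopped at 1 equiv H2
Reagents that add atoms: none
Why: Hydrogenolysis of the aryl benzyl ether is much faster than cleavage of the cyclic benzylic ethers (dihydrobenzofuran C2–O, chromanone C2–O), and no stereocentre is affected.

**Compound list**
1 | (+)-taxifolin | Oc1ccc(cc1O)[C@H]1Oc2cc(O)cc(O)c2C(=O)[C@@H]1O | starting material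
2 | 7,4'-bis-O-MOM taxifolin | COCOc1ccc(cc1O)[C@H]1Oc2cc(OCOC)cc(O)c2C(=O)[C@@H]1O | intermediate
3 | 3,4-di-O-acetyl-L-arabinal | CC(=O)O[C@@H]1C=COC[C@@H]1OC(C)=O | starting material
4 | [4-(benzyloxy)-3-methoxyphenyl]boronic acid | COc1cc(B(O)O)ccc1OCc1ccccc1 | starting material
5 | (3R,6S)-6-aryl-3,6-dihydro-2H-pyran-3-yl acetate (trans) | CC(=O)O[C@H]1CO[C@@H](C=C1)c1ccc(OCc2ccccc2)c(OC)c1 | intermediate
6 | taxifolin 3'-O-dihydropyranyl ether | COCOc1ccc(cc1O[C@H]2CO[C@@H](C=C2)c3ccc(OCc4ccccc4)c(OC)c3)[C@H]5Oc6cc(OCOC)cc(O)c6C(=O)[C@@H]5O | intermediate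
7 | Claisen product, 2'-C-(2-aryl-3,6-dihydro-2H-pyran-3-yl) phenol | COCOc1ccc([C@H]5Oc6cc(OCOC)cc(O)c6C(=O)[C@@H]5O)c(c1O)[C@H]2C=CCO[C@@H]2c3ccc(OCc4ccccc4)c(OC)c3 | intermediate
8 | seco-diol with C9 CH2OH and C7 2-hydroxyethyl ether | COCOc1ccc([C@H]5Oc6cc(OCOC)cc(O)c6C(=O)[C@@H]5O)c(c1O)[C@@H](CO)[C@H](OCCO)c3ccc(OCc4ccccc4)c(OC)c3 | intermediate
9 | O-benzyl target | COc1cc([C@@H]2Oc3c(O)ccc([C@H]4Oc5cc(O)cc(O)c5C(=O)[C@@H]4O)c3[C@H]2CO)ccc1OCc1ccccc1 | intermediate
10 | CID21589839 | COc1cc([C@@H]2Oc3c(O)ccc([C@H]4Oc5cc(O)cc(O)c5C(=O)[C@@H]4O)c3[C@H]2CO)ccc1O | target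

**Totals**
Total steps: 7. Longest linear sequence: 6 (steps 2–7 from the glycal, or steps 1, 3–7 from taxifolin).

**Three steps most likely to fail**
1. Step 4 (Claisen). C-2' is flanked by the chromanone-bearing carbon. The cyclic secondary allyl ether may instead eliminate (phenol 2 plus a 2H-pyran), migrate ortho(C-4')→para(C-6'), or the product may undergo retro-hetero-Diels–Alder if overheated. Fallback: use an acyclic (E)-secondary allyl ether with the same carbons. (R)-3-Buten-2-ol is cross-metathesised with ArCH(OTBS)CH=CH2 and the product joined to 2 by Mitsunobu inversion. The chair [3,3] shift then transfers the methyl-carbinol centre to C8, and the resulting propenyl group is ozonised to C9 as in step 5.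
2. Step 1 (3'/4' differentiation). The second MOM group has no real regiochemical bias, so about half the bis-MOM material is the wrong isomer. Fallback: take the regiochemistry from a pre-differentiated B ring. Protocatechualdehyde is protected selectively at the 4-OH (para to CHO), the ether/Claisen/ozonolysis sequence is run on that aldehyde, and the flavanonol is then built by chalcone formation, epoxidation and cyclisation. The price is that C2/C3 are no longer bought and the flavanonol diastereomers must be separated.
3. Step 3 (Pd etherification). Pseudoglycal 4-acetates ionise sluggishly, Pd must approach the guaiacyl face, and reversible ionisation of 6 could leak to the cis ether (which would give the C8 epimer). Fallback: switch to 3,4-di-O-acetyl-D-xylal. The same C-arylation gives the cis acetate; K2CO3/MeOH then frees the alcohol, and an irreversible Mitsunobu etherification with 2 (PPh3, DIAD, inversion) gives the same ether 6 at the cost of one extra step.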